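The vessel holds G, and L runs in over 50 s; the stirred flask then stands until 2.0 h.

| flask | L | G | remark | time |
|---|---|---|---|---|
| Thursday's | 0.025 M (fed, over 50 s) | 1.5 equiv | run made earlier; the fed solution adds 0.20 times the starting volume |  |
| Sunday's | 0.10 M (fed, over 50 s) | 1.5 equiv | run made earlier; the fed solution adds 0.20 times the starting volume |  |
| flask | 0.050 M (fed, over 50 s) | 1.50 equiv | the fed solution adds 0.20 times the starting volume | 2.0 h |

- Thursday's (time / min: L / %, Z / %): 20.0: 11.6, 23.9; 40.0: 11.4, 24.2; 60.0: 12.1, 23.8; 80.0: 11.9, 24.4; 90.0: 12.0, 23.4
- Sunday's (time / min: L / %, Z / %): 20.0: 0.1, 27.4; 40.0: 0.1, 27.3; 60.0: 0.5, 26.1; 80.0: 0, 27.2; 90.0: 0.2, 27.0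

(each reading ± 0.5 percentage points)

1. why nothing more happens at 2.0 h, or that something still does (forward and back rates have come level / all of L has reacted / G has run out first / it is still moving)
2. share of the L used up at 2.0 h
3. Z at 2.0 h, in percent of the L charged
4. E at 2.0 h, in percent of the L charged
5. Q at 2.0 h, in percent of the L charged

- amounts are per litre of the starting volume; all of the dose is in the solution fed
- the earlier runs were read with a standard deviation of 0.5 percentage points
- the reaction counts as stopped when no species that holds the L changes by six tenths of a point or more over the second half of the time

1. Both earlier runs lie flat from the first reading, Thursday's with 11.8 % of L left on average and Sunday's with 0.180 %, at the same equivalents of G. A flat line suggests a balance between L + G and a product. Thursday's run gives that balance a constant of 484 M⁻¹, which leaves about 4.13 % of L on Sunday. That is more than the reading, by far more than the scatter, so the balance goes.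

2. Suppose instead that L takes G one to one while G also decays by itself, in proportion to its own amount. Each L consumed then costs one G plus a share lost on the side, and summing over the run, with the flat line taken as the point where G ends, gives: G charged = L used + loss level × ln(L charged / L left). Amounts are per starting volume. Thursday's run puts at 0.00723 M the loss level, the concentration of L at which G goes to its own decay as fast as to L. For Sunday's run the balance gives 0.0992 % of L left, in line with the reading, and Sunday's readings played no part in the loss level.

3. In the new flask, G beyond one to one is 0.0250 M, which gives 3.15 % of L left. Objection: L left unreacted spares G, so the excess is larger. Feeding that back gives 2.53 %, and once more 2.64 %. Second objection: the balance takes L as present at once. But Thursday's feed also lasted 50 s, so that error sits partly inside the loss level. My conversion is 97.4 %.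

4. The forecast says G has run out first, with conversion 97.3 %, Z 26.3 %, E 35.5 % and Q 35.5 %. Its conversion lies close to mine but is not the same number. On E and Q it says: “The E/Q split is unmeasured, so I divide the remainder evenly, as a guess.”

5. The flask gives G has run out first, with conversion 97.3 %, Z 26.5 %, E 60.9 % and Q 8.76 %. Conversion and Z agree with the forecast; E and Q part from it.

    L + G → Q (k = 0.0387 M⁻¹ s⁻¹)
    G → J (k = 0.00222 s⁻¹)
    Z ⇌ E (K = 2.30, k = 0.0206 s⁻¹)
    L + G → Z (k = 0.386 M⁻¹ s⁻¹)
    L + G → D (k = 0.00520 M⁻¹ s⁻¹)

In this flask G, the limiting reagent, stands at 0 % at 2.00 h, and L stays at 2.7 % because of the turning of G into J: with that step taken away, conversion goes from 97.3 % to 100 %. With the loss level, that L left asks for 0.0748 M of G against 0.0750 M charged. In the neighbour flask with 0.900 equiv of G, the same balance at its conversion of 70.4 % asks for 0.0440 M against 0.0450 M charged.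

All runs are simulated from invented constants, noise included.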